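**Plan**
- Retrosynthesis: first the five O–benzyl bonds are cut, then O1–C8a of ring C (the aryl ether, key cut), then C2–C3 (enolate aroylation). The C6–CH3 and C8–CH3 bonds (cross-coupling) follow, and last C4–C4a (aryllithium plus Weinreb amide).
- Enabling feature: in ring A, C8a carries O1, lies ortho to C4a and so to the C4 ketone, and is meta to O5 and O7. A fluoride at C8a is therefore activated for addition–elimination, and the charge never falls on an oxygen-bearing carbon.
- Forward order: rings A and B are bought as 5-fluororesorcinol and a gallate-type ester. The C3–C4 unit is attached to ring A, both methyl groups are installed, ring B is joined through C2–C3, and ring C closes last.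
- Regiocontrol on ring A comes from electrophilic bromination: first next to fluorine and para to an ether, then exhaustively at the two remaining CH positions. Deprotonation is avoided because the F/OR-flanked and OR/OR-flanked CH sites would compete.
- Stereochemistry: the target is achiral and has no stereocentre. The only stereo-element on the way is the enol(ate) geometry of the diketone, which equilibrates and vanishes in ring C.

Key step: step 11

Remark: the target has no stereogenic unit, so "single enantiomer" reduces to the constitution shown and no step needs stereocontrol.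
Remark: the 1,3-diketone is written as its chelated enol. Because the central carbon bears a benzyloxy group, this geometry (O–H and C=O on the same side of C=C) has the CIP descriptor E, and the SMILES strings show it.
Remark: the three starting materials are taken as commercial.

Step 1
Reactants: 1 5-fluorobenzene-1,3-diol
Product: 2 1,3-bis(benzyloxy)-5-fluorobenzene
Conditions: BnBr (2.3 equiv), K2CO3, DMF, 60 °C
Reagents that add atoms: benzyl bromide, BrCc1ccccc1
Why: Twofold Williamson ether synthesis in which carbonate generates the phenoxides, the primary benzylic bromide alkylates them on oxygen, and the unactivated C–F bond stays untouched.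

Step 2
Reactants: 2 1,3-bis(benzyloxy)-5-fluorobenzene
Product: 3 1,5-bis(benzyloxy)-2-bromo-3-fluorobenzene
Conditions: NBS (1.0 equiv), MeCN, 0 °C → rt, dark
Reagents that add atoms: N-bromosuccinimide, O=C1CCC(=O)N1Br
Why: Electrophilic aromatic bromination; the two equivalent CH positions next to fluorine are para to one ether, ortho to the other and much less crowded than the CH between both benzyloxy groups, so one equivalent of NBS should mark only the future C4a.

Step 3
Reactants: 4 benzyloxyacetic acid
Product: 6 2-(benzyloxy)-N-methoxy-N-methylacetamide, via acyl imidazolide 5 (not isolated)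
Conditions: CDI, CH2Cl2, rt; then MeNH(OMe)·HCl, rt
Reagents that add atoms: N,O-dimethylhydroxylamine hydrochloride, CNOC.Cl
Why: Weinreb amide formation through CDI activation; acyl imidazolide 5 is a clean acyl donor towards the hydroxylamine and the benzyl ether is a bystander.

Step 4
Reactants: 3 1,5-bis(benzyloxy)-2-bromo-3-fluorobenzene; 6 2-(benzyloxy)-N-methoxy-N-methylacetamide
Product: 9 2-(benzyloxy)-1-[2,4-bis(benzyloxy)-6-fluorophenyl]ethan-1-one, via aryllithium 7 (not isolated), via tetrahedral adduct 8 (not isolated)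
Conditions: n-BuLi (1.05 equiv), THF, −78 °C, 20 min; then 6, −78 °C; 1 M HCl quench
Reagents that add atoms: none
Why: Bromine–lithium exchange followed by the Weinreb ketone synthesis; at −78 °C the exchange outruns deprotonation of the OCH2Ph groups and 7 does not yet lose LiF to an aryne, while the chelated adduct 8 withholds the ketone until the quench and so prevents double addition.

Step 5
Reactants: 9 2-(benzyloxy)-1-[2,4-bis(benzyloxy)-6-fluorophenyl]ethan-1-one
Product: 10 2-(benzyloxy)-1-[2,4-bis(benzyloxy)-3,5-dibromo-6-fluorophenyl]ethan-1-one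
Conditions: NBS (2.2 equiv), MeCN, rt → 40 °C, dark
Reagents that add atoms: N-bromosuccinimide, O=C1CCC(=O)N1Br
Why: Twofold electrophilic aromatic bromination; the last two ring CH positions are each ortho or para to both ethers and meta to the acyl group, so exhaustive bromination leaves no regiochemical choice, and dark polar conditions suppress radical attack at the benzylic and α-keto CH2 groups.

Step 6
Reactants: 10 2-(benzyloxy)-1-[2,4-bis(benzyloxy)-3,5-dibromo-6-fluorophenyl]ethan-1-one
Product: 11 2-(benzyloxy)-1-[2,4-bis(benzyloxy)-6-fluoro-3,5-dimethylphenyl]ethan-1-one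
Conditions: MeZnCl (3 equiv), Pd(OAc)2 (5 mol %), SPhos (10 mol %), THF, 60 °C
Reagents that add atoms: methylzinc chloride, C[Zn]Cl
Why: Twofold Negishi coupling; a bulky electron-rich biarylphosphine lets palladium insert into the doubly flanked C–Br bonds, methylzinc has no β-hydrogen, and the base-free medium spares the enolisable ketone and the C–F bond needed later.

Step 7
Reactants: 12 methyl 3,5-dihydroxy-4-methoxybenzoate
Product: 13 methyl 3,5-bis(benzyloxy)-4-methoxybenzoate
Conditions: BnBr (2.3 equiv), K2CO3, DMF, 60 °C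
Reagents that add atoms: benzyl bromide, BrCc1ccccc1
Why: Twofold Williamson ether synthesis on the two equivalent phenols, with the methyl ester and the 4-methoxy group inert to carbonate.

Step 8
Reactants: 13 methyl 3,5-bis(benzyloxy)-4-methoxybenzoate
Product: 15 3,5-bis(benzyloxy)-4-methoxybenzoic acid, via sodium carboxylate 14 (not isolated)
Conditions: NaOH, THF–MeOH–H2O, 50 °C; then 1 M HCl
Reagents that add atoms: sodium hydroxide, [Na+].[OH-]
Why: Saponification (BAc2 ester hydrolysis) of an unhindered benzoate, under which aryl benzyl and aryl methyl ethers are stable.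

Step 9
Reactants: 15 3,5-bis(benzyloxy)-4-methoxybenzoic acid
Product: 16 3,5-bis(benzyloxy)-4-methoxybenzoyl chloride
Conditions: (COCl)2, cat. DMF, CH2Cl2, 0 °C → rt; concentrated and used crude
Reagents that add atoms: oxalyl chloride, O=C(Cl)C(=O)Cl
Why: Acid chloride formation with oxalyl chloride under Vilsmeier-type DMF catalysis, a mild method that leaves the aryl ethers intact.

Step 10
Reactants: 11 2-(benzyloxy)-1-[2,4-bis(benzyloxy)-6-fluoro-3,5-dimethylphenyl]ethan-1-one; 16 3,5-bis(benzyloxy)-4-methoxybenzoyl chloride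
Product: 19 2-(benzyloxy)-1-[2,4-bis(benzyloxy)-6-fluoro-3,5-dimethylphenyl]-3-[3,5-bis(benzyloxy)-4-methoxyphenyl]propane-1,3-dione (chelated enol form), via lithium enolate 17 (not isolated), via lithium diketonate 18 (not isolated)
Conditions: LiHMDS (2.1 equiv), THF, −78 °C; then 16, −78 → −20 °C; 1 M HCl quench
Reagents that add atoms: none
Why: Crossed Claisen-type C-aroylation of a ketone enolate; the chelated enolate 17 attacks the aroyl chloride at carbon, any enol ester formed at oxygen is itself an acyl donor that funnels to the more stable diketonate, and the second equivalent of base stores the product as 18 so that it cannot quench 17.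

Step 11
Reactants: 19 2-(benzyloxy)-1-[2,4-bis(benzyloxy)-6-fluoro-3,5-dimethylphenyl]-3-[3,5-bis(benzyloxy)-4-methoxyphenyl]propane-1,3-dione (chelated enol form)
Product: 22 3,5,7-tris(benzyloxy)-2-[3,5-bis(benzyloxy)-4-methoxyphenyl]-6,8-dimethyl-4H-chromen-4-one, via cesium enolate 20 (not isolated), via Meisenheimer adduct 21 (not isolated)
Conditions: Cs2CO3 (2.5 equiv), 4 Å MS, dry DMSO, 80 °C
Reagents that add atoms: none
Why: Carbonate converts 19 into the delocalised enolate 20; after rotation about C3–C4 out of the chelated U-shape, which the weakly bound cesium ion permits, the ring-B-side oxygen adds to C8a ipso to fluorine to give adduct 21, whose charge rests on C8, C6 and C4a and drains from C4a into the C4 carbonyl, and loss of fluoride restores ring A (intramolecular SNAr, addition–elimination). The closest known reaction type is the metal-free, carbonate-mediated cyclisation of 1-(2-haloaryl)-1,3-diketones to flavones, with the base-induced closure of alkoxy-substituted 2-fluorobenzophenones to xanthones as the analogue for electron-rich rings. Ring C closes in a six-membered mode that is formally a 6-endo-trig conjugate addition to C8a=C4a–C4=O followed by β-elimination of fluoride. No stereocentre remains, because the sp3 carbon C8a of 21 becomes planar again, and the geometry required (O1 and C4 cis on C2=C3) is reached by equilibration of the diketonate. Three selectivities are needed: oxygen over carbon attack, secured because C3 could only form a four-membered ring; C8a–F over the equally ortho C5–OBn, secured by the much faster addition at a C–F carbon and the poor leaving ability of benzyloxide; and closure over retro-Claisen cleavage, secured by a dry, non-nucleophilic base in a dipolar aprotic solvent. The O5 and O7 ethers are meta to C8a and do not oppose the developing charge, whereas the two methyl groups on C6 and C8 oppose it only weakly.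

Step 12
Reactants: 22 3,5,7-tris(benzyloxy)-2-[3,5-bis(benzyloxy)-4-methoxyphenyl]-6,8-dimethyl-4H-chromen-4-one
Product: 23 3,5,7-trihydroxy-2-(3,5-dihydroxy-4-methoxyphenyl)-6,8-dimethyl-4H-chromen-4-one (6,8-di-C-methylmyricetin 4'-methyl ether)
Conditions: H2 (1 atm), 10% Pd/C, THF–MeOH, rt
Reagents that add atoms: none
Why: Catalytic hydrogenolysis of benzyl ethers; all five O–CH2Ph bonds are cleaved on palladium, whereas the aryl methyl ether, the C-methyl groups and the tetrasubstituted C2=C3 bond of the chromone should not be reduced at one atmosphere and room temperature.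

**Compound list**
1 | 5-fluorobenzene-1,3-diol (5-fluororesorcinol) | Oc1cc(O)cc(F)c1 | starting material
2 | 1,3-bis(benzyloxy)-5-fluorobenzene | Fc1cc(OCc2ccccc2)cc(OCc2ccccc2)c1 | intermediate
3 | 1,5-bis(benzyloxy)-2-bromo-3-fluorobenzene | Fc1cc(OCc2ccccc2)cc(OCc2ccccc2)c1Br | intermediate
4 | benzyloxyacetic acid | O=C(O)COCc1ccccc1 | starting material
5 | 2-(benzyloxy)-1-(1H-imidazol-1-yl)ethan-1-one (acyl imidazolide, formed in situ) | O=C(COCc1ccccc1)n1ccnc1 | intermediate
6 | 2-(benzyloxy)-N-methoxy-N-methylacetamide | CON(C)C(=O)COCc1ccccc1 | intermediate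
7 | [2,4-bis(benzyloxy)-6-fluorophenyl]lithium (formed in situ) | [Li]c1c(F)cc(OCc2ccccc2)cc1OCc1ccccc1 | intermediate
8 | lithium 2-(benzyloxy)-1-[2,4-bis(benzyloxy)-6-fluorophenyl]-1-[methoxy(methyl)amino]ethan-1-olate (racemic tetrahedral adduct, formed in situ) | [Li+].[O-]C(COCc1ccccc1)(N(C)OC)c1c(F)cc(OCc2ccccc2)cc1OCc1ccccc1 | intermediate
9 | 2-(benzyloxy)-1-[2,4-bis(benzyloxy)-6-fluorophenyl]ethan-1-one | O=C(COCc1ccccc1)c1c(F)cc(OCc2ccccc2)cc1OCc1ccccc1 | intermediate
10 | 2-(benzyloxy)-1-[2,4-bis(benzyloxy)-3,5-dibromo-6-fluorophenyl]ethan-1-one | O=C(COCc1ccccc1)c1c(F)c(Br)c(OCc2ccccc2)c(Br)c1OCc1ccccc1 | intermediate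
11 | 2-(benzyloxy)-1-[2,4-bis(benzyloxy)-6-fluoro-3,5-dimethylphenyl]ethan-1-one | O=C(COCc1ccccc1)c1c(F)c(C)c(OCc2ccccc2)c(C)c1OCc1ccccc1 | intermediate
12 | methyl 3,5-dihydroxy-4-methoxybenzoate | COC(=O)c1cc(O)c(OC)c(O)c1 | starting material
13 | methyl 3,5-bis(benzyloxy)-4-methoxybenzoate | COC(=O)c1cc(OCc2ccccc2)c(OC)c(OCc2ccccc2)c1 | intermediate
14 | sodium 3,5-bis(benzyloxy)-4-methoxybenzoate (formed in situ) | [Na+].[O-]C(=O)c1cc(OCc2ccccc2)c(OC)c(OCc2ccccc2)c1 | intermediate
15 | 3,5-bis(benzyloxy)-4-methoxybenzoic acid | O=C(O)c1cc(OCc2ccccc2)c(OC)c(OCc2ccccc2)c1 | intermediate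
16 | 3,5-bis(benzyloxy)-4-methoxybenzoyl chloride | O=C(Cl)c1cc(OCc2ccccc2)c(OC)c(OCc2ccccc2)c1 | intermediate
17 | lithium (Z)-2-(benzyloxy)-1-[2,4-bis(benzyloxy)-6-fluoro-3,5-dimethylphenyl]ethen-1-olate (formed in situ) | [Li+].[O-]/C(=C\OCc1ccccc1)c1c(F)c(C)c(OCc2ccccc2)c(C)c1OCc1ccccc1 | intermediate
18 | lithium diketonate of 19 (formed in situ) | [Li+].COc1c(OCc2ccccc2)cc(/C([O-])=C(\OCc2ccccc2)C(=O)c2c(F)c(C)c(OCc3ccccc3)c(C)c2OCc2ccccc2)cc1OCc1ccccc1 | intermediate
19 | (E)-2-(benzyloxy)-1-[2,4-bis(benzyloxy)-6-fluoro-3,5-dimethylphenyl]-3-[3,5-bis(benzyloxy)-4-methoxyphenyl]-3-hydroxyprop-2-en-1-one, the chelated enol of the propane-1,3-dione | COc1c(OCc2ccccc2)cc(/C(O)=C(\OCc2ccccc2)C(=O)c2c(F)c(C)c(OCc3ccccc3)c(C)c2OCc2ccccc2)cc1OCc1ccccc1 | intermediate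
20 | cesium enolate of 19 (formed in situ) | [Cs+].COc1c(OCc2ccccc2)cc(/C([O-])=C(\OCc2ccccc2)C(=O)c2c(F)c(C)c(OCc3ccccc3)c(C)c2OCc2ccccc2)cc1OCc1ccccc1 | intermediate
21 | cesium 3,5,7-tris(benzyloxy)-2-[3,5-bis(benzyloxy)-4-methoxyphenyl]-8a-fluoro-6,8-dimethyl-8aH-chromen-4-olate (racemic σ-adduct, formed in situ) | [Cs+].[O-]C1=C2C(OCc3ccccc3)=C(C)C(OCc3ccccc3)=C(C)C2(F)OC(c2cc(OCc3ccccc3)c(OC)c(OCc3ccccc3)c2)=C1OCc1ccccc1 | intermediate
22 | 3,5,7-tris(benzyloxy)-2-[3,5-bis(benzyloxy)-4-methoxyphenyl]-6,8-dimethyl-4H-chromen-4-one | COc1c(OCc2ccccc2)cc(-c2oc3c(C)c(OCc4ccccc4)c(C)c(OCc4ccccc4)c3c(=O)c2OCc2ccccc2)cc1OCc1ccccc1 | intermediate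
23 | 3,5,7-trihydroxy-2-(3,5-dihydroxy-4-methoxyphenyl)-6,8-dimethyl-4H-chromen-4-one (achiral) | COc1c(O)cc(-c2oc3c(C)c(O)c(C)c(O)c3c(=O)c2O)cc1O | target

**Totals**
Total step count: 12. Longest linear sequence: 8 (steps 1, 2, 4, 5, 6, 10, 11, 12).

**The three steps most likely to fail**

(a) The ring closure, step 11.
- What may go wrong: the ipso addition may be too slow. Ring A is hexasubstituted and electron-rich, and the C4 ketone is twisted out of the ring plane by its two ortho substituents. At the temperature then required, retro-Claisen fragmentation of the diketonate could overtake closure.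
- Fallback: it keeps the O1–C8a disconnection but strengthens the activation. It sets out from 10 and carries both bromine atoms through the cyclisation.
- Aroylation of 10 with 16 under the conditions of step 10 should give 2-(benzyloxy)-1-[2,4-bis(benzyloxy)-3,5-dibromo-6-fluorophenyl]-3-[3,5-bis(benzyloxy)-4-methoxyphenyl]propane-1,3-dione F1.
- In F1 the halogens sit on the very carbons (C6 and C8) that take up the Meisenheimer charge. Cs2CO3 in DMSO should therefore close ring C near room temperature to 3,5,7-tris(benzyloxy)-2-[3,5-bis(benzyloxy)-4-methoxyphenyl]-6,8-dibromo-4H-chromen-4-one F2.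
- A twofold Suzuki–Miyaura methylation (trimethylboroxine, Pd(dppf)Cl2, K2CO3, dioxane, 100 °C) then acts on a non-enolisable chromone free of C–F. It comes back to the route at 22.

(b) The C-aroylation, step 10.
- What may go wrong: acylation at the enolate oxygen, proton transfer from product to unreacted enolate, and consumption of the acid chloride by the excess amide base may all erode the C–C bond formation.
- Fallback: the acyl transfer is replaced by an aldol addition and an oxidation. It sets out from 13 for the ring-B partner and from 11 through its enolate 17.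
- LiAlH4 in THF at 0 °C should reduce 13 to [3,5-bis(benzyloxy)-4-methoxyphenyl]methanol F3.
- MnO2 in CH2Cl2 should oxidise F3 to 3,5-bis(benzyloxy)-4-methoxybenzaldehyde F4.
- Addition of 17 to F4 at −78 °C can occur only at carbon. It should give 2-(benzyloxy)-1-[2,4-bis(benzyloxy)-6-fluoro-3,5-dimethylphenyl]-3-[3,5-bis(benzyloxy)-4-methoxyphenyl]-3-hydroxypropan-1-one F5 as a racemic syn/anti mixture.
- Both stereocentres of F5 are erased by Dess–Martin oxidation (CH2Cl2, NaHCO3, rt), which comes back to the route at 19.

(c) The twofold methylation, step 6.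
- What may go wrong: oxidative addition at C–Br bonds flanked on both sides may be slow. The sequence could then stall after the first coupling or drift into protodebromination.
- Fallback: palladium is avoided and the methyl groups are brought in as MeI on aryllithiums before any ketone is present. It sets out from 1.
- Iodination with I2 and NaHCO3 in water at 0 °C goes, for resorcinols, to the carbon between the two hydroxy groups. It should give 5-fluoro-2-iodobenzene-1,3-diol F6.
- BnBr and K2CO3 in DMF then give 1,3-bis(benzyloxy)-5-fluoro-2-iodobenzene F7.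
- Iodine–lithium exchange (n-BuLi, THF, −78 °C) and quenching with MeI give the symmetric 1,3-bis(benzyloxy)-5-fluoro-2-methylbenzene F8.
- The two remaining CH positions of F8 are equivalent, so NBS (2.1 equiv, MeCN) should give 1,3-bis(benzyloxy)-4,6-dibromo-5-fluoro-2-methylbenzene F9 without any regiochemical choice.
- Exchange of one bromine (n-BuLi, 1.0 equiv, −78 °C) and quenching with MeI give 1,3-bis(benzyloxy)-4-bromo-5-fluoro-2,6-dimethylbenzene F10.
- A last bromine–lithium exchange, followed by addition of 6 as in step 4, comes back to the route at 11.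

**Further compounds**
F1 | step 11 | 2-(benzyloxy)-1-[2,4-bis(benzyloxy)-3,5-dibromo-6-fluorophenyl]-3-[3,5-bis(benzyloxy)-4-methoxyphenyl]propane-1,3-dione (chelated enol form) | COc1c(OCc2ccccc2)cc(/C(O)=C(\OCc2ccccc2)C(=O)c2c(F)c(Br)c(OCc3ccccc3)c(Br)c2OCc2ccccc2)cc1OCc1ccccc1
F2 | step 11 | 3,5,7-tris(benzyloxy)-2-[3,5-bis(benzyloxy)-4-methoxyphenyl]-6,8-dibromo-4H-chromen-4-one | COc1c(OCc2ccccc2)cc(-c2oc3c(Br)c(OCc4ccccc4)c(Br)c(OCc4ccccc4)c3c(=O)c2OCc2ccccc2)cc1OCc1ccccc1
F3 | step 10 | [3,5-bis(benzyloxy)-4-methoxyphenyl]methanol | COc1c(OCc2ccccc2)cc(CO)cc1OCc1ccccc1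
F4 | step 10 | 3,5-bis(benzyloxy)-4-methoxybenzaldehyde | COc1c(OCc2ccccc2)cc(C=O)cc1OCc1ccccc1
F5 | step 10 | 2-(benzyloxy)-1-[2,4-bis(benzyloxy)-6-fluoro-3,5-dimethylphenyl]-3-[3,5-bis(benzyloxy)-4-methoxyphenyl]-3-hydroxypropan-1-one (racemic syn/anti mixture) | COc1c(OCc2ccccc2)cc(C(O)C(OCc2ccccc2)C(=O)c2c(F)c(C)c(OCc3ccccc3)c(C)c2OCc2ccccc2)cc1OCc1ccccc1
F6 | step 6 | 5-fluoro-2-iodobenzene-1,3-diol | Oc1cc(F)cc(O)c1I
F7 | step 6 | 1,3-bis(benzyloxy)-5-fluoro-2-iodobenzene | Fc1cc(OCc2ccccc2)c(I)c(OCc2ccccc2)c1
F8 | step 6 | 1,3-bis(benzyloxy)-5-fluoro-2-methylbenzene | Cc1c(OCc2ccccc2)cc(F)cc1OCc1ccccc1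
F9 | step 6 | 1,3-bis(benzyloxy)-4,6-dibromo-5-fluoro-2-methylbenzene | Cc1c(OCc2ccccc2)c(Br)c(F)c(Br)c1OCc1ccccc1
F10 | step 6 | 1,3-bis(benzyloxy)-4-bromo-5-fluoro-2,6-dimethylbenzene | Cc1c(F)c(Br)c(OCc2ccccc2)c(C)c1OCc1ccccc1
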